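**Plan**

1. Retrosynthetic cuts: first the lower C4 carbinol (back to a ketone) and all O-protecting groups; then ring C of the upper unit at O1–C2 and C4a–C4 in one operation, which releases a mono-phenolic pyrogallol ketal and a cis-epoxy alcohol chain on C6 of a dihydroflavonol; then that chain at the C6–carbinol carbon and carbinol–alkyne bonds (carbonylative Sonogashira); last the lower ring C at O1–C2 and the chalcone C=C.
2. Enabling feature: in the upper unit C4a is the ring A carbon ortho to the ring oxygen O1 (a phenol oxygen with a free ortho carbon, a 1,3-bis-nucleophile), and C2 and C4 of ring C are both benzylic (C2 on ring B; C4 on lower ring A, ortho to its O7 and para to its O1), so C2–C3–C4 can be delivered as a 1,3-bis-electrophile: an SN2-active epoxide carbon (C2) and an ionisable carbinol (C4).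
3. Forward order: lower ring A (gallacetophenone) → chalcone → lower ring C → three-carbon chain on C6 → upper ring C fused onto a pyrogallol-derived ring A → deprotection → lower C4 reduction.
4. Stereochemistry: lower C2/C3 from a Juliá–Colonna epoxidation; lower C4 from substrate-controlled NaBH4 reduction; upper C2/C3 from a hydroxyl-directed epoxidation relayed from a temporary C4 carbinol (Midland reduction); upper C2 is then inverted by SN2 and upper C4 is set in the ring closure.
5. Helpers removed at the end: benzyl carbonate on ring B (keeps C2 from ionising), diphenylmethylene ketal, benzyl ethers, and the lower C4 ketone (switches off lower ring A and its C4).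

Key step: step 13

Assumption: flavan numbering is used for both units (O1, C2, C3, C4, C4a, C5 to C8, C8a; ring A the fused benzene ring, ring B the 2-aryl group, ring C the pyran ring), "upper" is the unit bonded through its C4, and 4-ethynylphenol is taken as a commercial material.

**Step 1**
Reactants: 1 pyrogallol
Product: 2 2,2-diphenyl-1,3-benzodioxol-4-ol
Conditions: Ph2CCl2 (1.1 equiv), neat, 170 °C, N2 sweep
Reagents that add atoms: dichlorodiphenylmethane, ClC(Cl)(c1ccccc1)c1ccccc1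
Why: Ketalisation of a catechol unit by a gem-dichloride (double substitution with loss of HCl); the two vicinal OH pairs of pyrogallol are equivalent, so one mono-phenol should result.

**Step 2**
Reactants: 3 4-ethynylphenol
Product: 4 benzyl 4-ethynylphenyl carbonate
Conditions: CbzCl, K2CO3, acetone, 0 °C to rt
Reagents that add atoms: benzyl chloroformate, O=C(Cl)OCc1ccccc1
Why: O-acylation of the phenol (carbonate formation) installs an electron-withdrawing, hydrogenolysable mask on the future ring B oxygen.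

**Step 3**
Reactants: 5 1-(2,3,4-trihydroxyphenyl)ethanone
Product: 6 1-[3,4-bis(benzyloxy)-2-hydroxyphenyl]ethanone
Conditions: BnBr (2.1 equiv), K2CO3, DMF, rt
Reagents that add atoms: benzyl bromide, BrCc1ccccc1
Why: Williamson etherification; the 2-OH is hydrogen-bonded to the acetyl carbonyl and flanked on both sides, so the 3- and 4-OH should react first.

**Step 4**
Reactants: 6 1-[3,4-bis(benzyloxy)-2-hydroxyphenyl]ethanone
Product: 7 1-[3,4-bis(benzyloxy)-2-hydroxy-5-iodophenyl]ethanone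
Conditions: NIS, TsOH (cat.), MeCN, rt
Reagents that add atoms: N-iodosuccinimide, O=C1CCC(=O)N1I
Why: Electrophilic aromatic iodination para to the free phenol; C5 is the only open position activated by it and is also ortho to the 4-benzyloxy group.

**Step 5**
Reactants: 7 1-[3,4-bis(benzyloxy)-2-hydroxy-5-iodophenyl]ethanone
Product: 8 1-[3,4-bis(benzyloxy)-5-iodo-2-(methoxymethoxy)phenyl]ethanone
Conditions: NaH, MOMCl, DMF, 0 °C
Reagents that add atoms: chloromethyl methyl ether, COCCl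
Why: Williamson-type O-alkylation of the sodium phenoxide, which masks the phenol for the base-mediated steps that follow.

**Step 6**
Reactants: 8 1-[3,4-bis(benzyloxy)-5-iodo-2-(methoxymethoxy)phenyl]ethanone, 9 4-(benzyloxy)benzaldehyde
Product: 10 (E)-1-[3,4-bis(benzyloxy)-5-iodo-2-(methoxymethoxy)phenyl]-3-[4-(benzyloxy)phenyl]prop-2-en-1-one
Conditions: KOH, EtOH–THF, rt
Reagents that add atoms: none
Why: Claisen–Schmidt condensation (aldol addition, then E1cB dehydration) should give the (E)-enone.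

**Step 7**
Reactants: 10 (E)-1-[3,4-bis(benzyloxy)-5-iodo-2-(methoxymethoxy)phenyl]-3-[4-(benzyloxy)phenyl]prop-2-en-1-one
Product: 11 [3,4-bis(benzyloxy)-5-iodo-2-(methoxymethoxy)phenyl]{(2R,3S)-3-[4-(benzyloxy)phenyl]oxiran-2-yl}methanone
Conditions: poly-L-leucine, urea·H2O2, DBU, THF, rt
Reagents that add atoms: urea–hydrogen peroxide, NC(N)=O.OO
Why: Juliá–Colonna epoxidation; the helical poly-L-leucine binds the enone and the hydroperoxide anion and directs conjugate addition to one face, which sets both epoxide carbons (2R,3S) under catalyst control.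

**Step 8**
Reactants: 11 [3,4-bis(benzyloxy)-5-iodo-2-(methoxymethoxy)phenyl]{(2R,3S)-3-[4-(benzyloxy)phenyl]oxiran-2-yl}methanone
Product: 13 (2R,3R)-7,8-bis(benzyloxy)-2-[4-(benzyloxy)phenyl]-3-hydroxy-6-iodochroman-4-one, via free 2'-phenol epoxy ketone 12 (not isolated)
Conditions: HCl (3 M in MeOH), THF, 45 °C
Reagents that add atoms: none
Why: Acidic acetal cleavage frees the phenol, which opens the epoxide at the benzylic carbon in a 6-endo-tet cyclisation with inversion, so the retained carbinol carbon (future C3) controls C2 and the 2,3-trans dihydroflavonol should form.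

**Step 9**
Reactants: 13 (2R,3R)-7,8-bis(benzyloxy)-2-[4-(benzyloxy)phenyl]-3-hydroxy-6-iodochroman-4-one, 4 benzyl 4-ethynylphenyl carbonate
Product: 14 benzyl 4-{3-[(2R,3R)-7,8-bis(benzyloxy)-2-(4-benzyloxyphenyl)-3-hydroxy-4-oxochroman-6-yl]-3-oxoprop-1-yn-1-yl}phenyl carbonate
Conditions: PdCl2(PPh3)2 (5 mol%), CuI (5 mol%), CO (1 atm), Et3N, THF, rt
Reagents that add atoms: carbon monoxide, [C-]#[O+]
Why: Carbonylative Sonogashira coupling; the aryl palladium iodide inserts CO and the acyl palladium species couples with the copper acetylide of 4.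

**Step 10**
Reactants: 14 benzyl 4-{3-[(2R,3R)-7,8-bis(benzyloxy)-2-(4-benzyloxyphenyl)-3-hydroxy-4-oxochroman-6-yl]-3-oxoprop-1-yn-1-yl}phenyl carbonate
Product: 15 benzyl 4-{(3R)-3-[(2R,3R)-7,8-bis(benzyloxy)-2-(4-benzyloxyphenyl)-3-hydroxy-4-oxochroman-6-yl]-3-hydroxyprop-1-yn-1-yl}phenyl carbonate
Conditions: (S)-Alpine-borane (B-isopinocampheyl-9-BBN, 3 equiv), THF, rt; CH3CHO; HOCH2CH2NH2
Reagents that add atoms: none
Why: Midland reduction; hydride passes from the pinanyl group through a boat-like six-membered transition state with the slim alkyne on the hindered side, which should set the temporary (R)-carbinol under reagent control, and the ynone reacts far faster than the deactivated chromanone carbonyl.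

**Step 11**
Reactants: 15 benzyl 4-{(3R)-3-[(2R,3R)-7,8-bis(benzyloxy)-2-(4-benzyloxyphenyl)-3-hydroxy-4-oxochroman-6-yl]-3-hydroxyprop-1-yn-1-yl}phenyl carbonate
Product: 16 benzyl 4-{(1Z,3R)-3-[(2R,3R)-7,8-bis(benzyloxy)-2-(4-benzyloxyphenyl)-3-hydroxy-4-oxochroman-6-yl]-3-hydroxyprop-1-en-1-yl}phenyl carbonate
Conditions: H2 (1 atm), Pd/CaCO3 poisoned with Pb(OAc)2 (Lindlar), quinoline, EtOAc, rt
Reagents that add atoms: none
Why: Lindlar semihydrogenation; syn delivery of H2 on the poisoned palladium surface should give the (Z)-alkene and leave the benzyl groups intact.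

**Step 12**
Reactants: 16 benzyl 4-{(1Z,3R)-3-[(2R,3R)-7,8-bis(benzyloxy)-2-(4-benzyloxyphenyl)-3-hydroxy-4-oxochroman-6-yl]-3-hydroxyprop-1-en-1-yl}phenyl carbonate
Product: 17 benzyl 4-{(2S,3R)-3-[(S)-[(2R,3R)-7,8-bis(benzyloxy)-2-(4-benzyloxyphenyl)-3-hydroxy-4-oxochroman-6-yl](hydroxy)methyl]oxiran-2-yl}phenyl carbonate
Conditions: mCPBA, NaHCO3, CH2Cl2, 0 °C
Reagents that add atoms: 3-chloroperoxybenzoic acid, OOC(=O)c1cccc(Cl)c1
Why: Hydroxyl-directed (Henbest) peracid epoxidation of a (Z)-allylic alcohol; A(1,3) strain holds the carbinol hydrogen in the alkene plane and the hydrogen-bonded peracid is delivered to the OH face, which should set both epoxide carbons (threo, cis-epoxide) from the C4 carbinol.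

**Step 13**
Reactants: 17 benzyl 4-{(2S,3R)-3-[(S)-[(2R,3R)-7,8-bis(benzyloxy)-2-(4-benzyloxyphenyl)-3-hydroxy-4-oxochroman-6-yl](hydroxy)methyl]oxiran-2-yl}phenyl carbonate, 2 2,2-diphenyl-1,3-benzodioxol-4-ol
Product: 19 benzyl 4-{(2R,3R,4R)-4-[(2R,3R)-7,8-bis(benzyloxy)-2-(4-benzyloxyphenyl)-3-hydroxy-4-oxochroman-6-yl]-3-hydroxy-7,8-(diphenylmethylenedioxy)chroman-2-yl}phenyl carbonate, via ring-opened aryl ether 18 (not isolated)
Conditions: 2 (1.5 equiv), Eu(O3SCF3)3 (0.3 equiv), 4 Å MS, ClCH2CH2Cl, 40 °C; then Sc(O3SCF3)3 (0.1 equiv), (CF3)2CHOH, 0 to 25 °C, same flask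
Reagents that add atoms: none
Why: Proposed new method: the europium triflate chelates the C4 hydroxyl and the epoxide oxygen of 17, and the single free OH of 2 opens the cis-epoxide at the benzylic carbon C2 with inversion (O1–C2); the stronger scandium triflate in hexafluoroisopropanol then ionises the C4 hydroxyl, which sits on a carbon benzylic to lower ring A (ortho to its O7, para to its O1), and the only free ortho carbon of the aryl ether (C4a, para to the ketal oxygen on C7) captures the cation (C4a–C4). The closest known reaction types are the hydroxyl-directed, Lewis-acid-catalysed distal opening of 2,3-epoxy alcohols by O-nucleophiles and the dehydrative intramolecular Friedel–Crafts alkylation of benzylic alcohols to 4-arylchromans, telescoped here into a formal (3+3) annulation that has not been shown on a 1,3-diaryl epoxy alcohol. The O1–C2 bond is made intermolecularly and ring C is then closed in a 6-exo-trig Friedel–Crafts mode at the C4 cation. C2 is set by SN2 inversion of the cis-epoxide and C3 is carried over from it, which gives the 2,3-cis relation; C4 is set in the ring closure, which should run through the conformer with H-3 eclipsing the plane of the cationic aryl group (least A(1,3) strain against H-5 of the lower unit) and the C3–O bond anti to the incoming C4a, placing the lower aryl group trans to 3-OH. The step needs O-alkylation at C2 before any C-alkylation and ionisation at C4 only: the carbonate on ring B keeps C2 SN2-like and non-ionisable, the C4 ketone of the lower unit removes the second benzylic leaving group and tames lower ring A, and 2 offers one OH and one free ortho carbon.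

**Step 14**
Reactants: 19 benzyl 4-{(2R,3R,4R)-4-[(2R,3R)-7,8-bis(benzyloxy)-2-(4-benzyloxyphenyl)-3-hydroxy-4-oxochroman-6-yl]-3-hydroxy-7,8-(diphenylmethylenedioxy)chroman-2-yl}phenyl carbonate
Product: 20 (2R,3R)-3,7,8-trihydroxy-2-(4-hydroxyphenyl)-6-[(2R,3R,4S)-3,7,8-trihydroxy-2-(4-hydroxyphenyl)chroman-4-yl]chroman-4-one
Conditions: H2 (1 atm), Pd(OH)2/C, THF–MeOH, rt
Reagents that add atoms: none
Why: Catalytic hydrogenolysis should cleave the three benzyl ethers, the benzyl carbonate (with loss of CO2) and the diphenylmethylene ketal while the deactivated aryl ketone and the ring benzylic C–O bonds stay, as in flavanoid benzyl ether deprotections (the upper C4 descriptor changes from R to S only because the CIP ranking changes).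

**Step 15**
Reactants: 20 (2R,3R)-3,7,8-trihydroxy-2-(4-hydroxyphenyl)-6-[(2R,3R,4S)-3,7,8-trihydroxy-2-(4-hydroxyphenyl)chroman-4-yl]chroman-4-one
Product: 21 (2R,3S,4R)-2-(4-hydroxyphenyl)-6-[(2R,3R,4S)-3,7,8-trihydroxy-2-(4-hydroxyphenyl)chroman-4-yl]chroman-3,4,7,8-tetrol
Conditions: NaBH4, EtOH, 0 °C to rt, Ar; AcOH quench
Reagents that add atoms: none
Why: Borohydride reduction of a 2,3-trans dihydroflavonol; axial hydride addition to the half-chair with equatorial 2-aryl and 3-OH should give the equatorial 4-OH trans to 3-OH (substrate control, the usual outcome for this class), which sets the lower C4 as R.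

**Compound list**

1 | pyrogallol | Oc1cccc(O)c1O | starting material
2 | 2,2-diphenyl-1,3-benzodioxol-4-ol | Oc1cccc2OC(c3ccccc3)(c3ccccc3)Oc12 | intermediate
3 | 4-ethynylphenol | C#Cc1ccc(O)cc1 | starting material
4 | benzyl 4-ethynylphenyl carbonate | C#Cc1ccc(OC(=O)OCc2ccccc2)cc1 | intermediate
5 | 1-(2,3,4-trihydroxyphenyl)ethanone | CC(=O)c1ccc(O)c(O)c1O | starting material
6 | 1-[3,4-bis(benzyloxy)-2-hydroxyphenyl]ethanone | CC(=O)c1ccc(OCc2ccccc2)c(OCc2ccccc2)c1O | intermediate
7 | 1-[3,4-bis(benzyloxy)-2-hydroxy-5-iodophenyl]ethanone | CC(=O)c1cc(I)c(OCc2ccccc2)c(OCc2ccccc2)c1O | intermediate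
8 | 1-[3,4-bis(benzyloxy)-5-iodo-2-(methoxymethoxy)phenyl]ethanone | CC(=O)c1cc(I)c(OCc2ccccc2)c(OCc2ccccc2)c1OCOC | intermediate
9 | 4-(benzyloxy)benzaldehyde | O=Cc1ccc(OCc2ccccc2)cc1 | starting material
10 | (E)-1-[3,4-bis(benzyloxy)-5-iodo-2-(methoxymethoxy)phenyl]-3-[4-(benzyloxy)phenyl]prop-2-en-1-one | O=C(/C=C/c1ccc(OCc2ccccc2)cc1)c1cc(I)c(OCc2ccccc2)c(OCc2ccccc2)c1OCOC | intermediate
11 | [3,4-bis(benzyloxy)-5-iodo-2-(methoxymethoxy)phenyl]{(2R,3S)-3-[4-(benzyloxy)phenyl]oxiran-2-yl}methanone | O=C([C@@H]1O[C@H]1c1ccc(OCc2ccccc2)cc1)c1cc(I)c(OCc2ccccc2)c(OCc2ccccc2)c1OCOC | intermediate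
12 | [3,4-bis(benzyloxy)-2-hydroxy-5-iodophenyl]{(2R,3S)-3-[4-(benzyloxy)phenyl]oxiran-2-yl}methanone | O=C([C@@H]1O[C@H]1c1ccc(OCc2ccccc2)cc1)c1cc(I)c(OCc2ccccc2)c(OCc2ccccc2)c1O | intermediate (not isolated)
13 | (2R,3R)-7,8-bis(benzyloxy)-2-[4-(benzyloxy)phenyl]-3-hydroxy-6-iodochroman-4-one | Ic1cc2c(c(OCc3ccccc3)c1OCc1ccccc1)O[C@H](c1ccc(OCc3ccccc3)cc1)[C@@H](O)C2=O | intermediate
14 | benzyl 4-{3-[(2R,3R)-7,8-bis(benzyloxy)-2-(4-benzyloxyphenyl)-3-hydroxy-4-oxochroman-6-yl]-3-oxoprop-1-yn-1-yl}phenyl carbonate | O=C(C#Cc1ccc(OC(=O)OCc2ccccc2)cc1)c1cc2c(c(OCc3ccccc3)c1OCc1ccccc1)O[C@H](c1ccc(OCc3ccccc3)cc1)[C@@H](O)C2=O | intermediate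
15 | benzyl 4-{(3R)-3-[(2R,3R)-7,8-bis(benzyloxy)-2-(4-benzyloxyphenyl)-3-hydroxy-4-oxochroman-6-yl]-3-hydroxyprop-1-yn-1-yl}phenyl carbonate | O=C(OCc1ccccc1)Oc1ccc(C#C[C@@H](O)c2cc3c(c(OCc4ccccc4)c2OCc2ccccc2)O[C@H](c2ccc(OCc4ccccc4)cc2)[C@@H](O)C3=O)cc1 | intermediate
16 | benzyl 4-{(1Z,3R)-3-[(2R,3R)-7,8-bis(benzyloxy)-2-(4-benzyloxyphenyl)-3-hydroxy-4-oxochroman-6-yl]-3-hydroxyprop-1-en-1-yl}phenyl carbonate | O=C(OCc1ccccc1)Oc1ccc(/C=C\[C@@H](O)c2cc3c(c(OCc4ccccc4)c2OCc2ccccc2)O[C@H](c2ccc(OCc4ccccc4)cc2)[C@@H](O)C3=O)cc1 | intermediate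
17 | benzyl 4-{(2S,3R)-3-[(S)-[(2R,3R)-7,8-bis(benzyloxy)-2-(4-benzyloxyphenyl)-3-hydroxy-4-oxochroman-6-yl](hydroxy)methyl]oxiran-2-yl}phenyl carbonate | O=C(OCc1ccccc1)Oc1ccc([C@@H]2O[C@@H]2[C@@H](O)c2cc3c(c(OCc4ccccc4)c2OCc2ccccc2)O[C@H](c2ccc(OCc4ccccc4)cc2)[C@@H](O)C3=O)cc1 | intermediate
18 | benzyl 4-{(1R,2R,3S)-3-[(2R,3R)-7,8-bis(benzyloxy)-2-(4-benzyloxyphenyl)-3-hydroxy-4-oxochroman-6-yl]-1-[(2,2-diphenyl-1,3-benzodioxol-4-yl)oxy]-2,3-dihydroxypropyl}phenyl carbonate | O=C(OCc1ccccc1)Oc1ccc([C@@H](Oc2cccc3OC(c4ccccc4)(c4ccccc4)Oc23)[C@H](O)[C@@H](O)c2cc3c(c(OCc4ccccc4)c2OCc2ccccc2)O[C@H](c2ccc(OCc4ccccc4)cc2)[C@@H](O)C3=O)cc1 | intermediate (not isolated)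
19 | benzyl 4-{(2R,3R,4R)-4-[(2R,3R)-7,8-bis(benzyloxy)-2-(4-benzyloxyphenyl)-3-hydroxy-4-oxochroman-6-yl]-3-hydroxy-7,8-(diphenylmethylenedioxy)chroman-2-yl}phenyl carbonate | O=C(OCc1ccccc1)Oc1ccc([C@H]2Oc3c(ccc4OC(c5ccccc5)(c5ccccc5)Oc34)[C@H](c3cc4c(c(OCc5ccccc5)c3OCc3ccccc3)O[C@H](c3ccc(OCc5ccccc5)cc3)[C@@H](O)C4=O)[C@H]2O)cc1 | intermediate
20 | (2R,3R)-3,7,8-trihydroxy-2-(4-hydroxyphenyl)-6-[(2R,3R,4S)-3,7,8-trihydroxy-2-(4-hydroxyphenyl)chroman-4-yl]chroman-4-one | Oc1ccc([C@H]2Oc3c(ccc(O)c3O)[C@H](c3cc4c(c(O)c3O)O[C@H](c3ccc(O)cc3)[C@@H](O)C4=O)[C@H]2O)cc1 | intermediate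
21 | (2R,3S,4R)-2-(4-hydroxyphenyl)-6-[(2R,3R,4S)-3,7,8-trihydroxy-2-(4-hydroxyphenyl)chroman-4-yl]chroman-3,4,7,8-tetrol | Oc1ccc([C@H]2Oc3c(ccc(O)c3O)[C@H](c3cc4c(c(O)c3O)O[C@H](c3ccc(O)cc3)[C@@H](O)[C@@H]4O)[C@H]2O)cc1 | target

**Step count and risks**

Total steps: 15. Longest linear sequence: 13 steps (steps 3 to 15, from 1-(2,3,4-trihydroxyphenyl)ethanone).

Steps most likely to fail:

1. Step 13 (proposed new method). What may go wrong: C-alkylation of the phenol at the activated epoxide instead of O-alkylation; aryl or hydride shift (semipinacol type) in the Lewis-acid-bound epoxy alcohol or in the C4 cation; poor facial selectivity in the ring closure, giving the 3,4-cis isomer.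
Fallback (known Mitsunobu etherification and epoxide–arene cyclisation), setting out from 15 and coming back at 19. A Meyer–Schuster rearrangement of 15 (Ph3PAuN(SO2CF3)2, MeOH, toluene, rt) should give the transposed (E)-enone F1. Luche reduction at −78 °C (NaBH4, CeCl3, MeOH–THF), where the vinylogous-ester chromanone carbonyl is much less electrophilic, should give the (E)-allylic alcohol F2 as a pair of carbinol epimers. Sharpless epoxidation with kinetic resolution (Ti(OiPr)4, L-(+)-diisopropyl tartrate, t-BuOOH, 4 Å MS, CH2Cl2, −20 °C) should convert the (R)-epimer into the erythro trans-epoxy alcohol F3. Mitsunobu etherification with 2 (PPh3, DIAD, THF, 0 °C) should give the aryl ether epoxide F4 with inversion at C2. A 6-endo epoxide–arene cyclisation in (CF3)2CHOH (or with BF3·OEt2 in CH2Cl2 at −40 °C), with inversion at C4, should then give 19.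

2. Step 8. What may go wrong: SN1 opening of the epoxide at the 4-alkoxybenzylic carbon by methanol or chloride with loss of configuration at C2, and aroyl migration to an isoflavone-type by-product.

3. Step 10. What may go wrong: slow hydride transfer to the hindered diaryl ynone, which lets the reagent dissociate to achiral 9-BBN and erodes the carbinol configuration on which the epoxide configuration depends.
Fallback (carbonyl addition instead of reduction), setting out from 13 and coming back at 15, bypassing 14. A Stille-type reductive carbonylation (Pd(PPh3)4, CO, Bu3SnH added slowly, THF, 50 °C) should give the 6-carbaldehyde F5. Zinc-mediated asymmetric alkynylation with 4 (Me2Zn, the ProPhenol ligand enantiomer that gives the (R)-carbinol, toluene, 0 °C) should then give 15.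

**Further compounds**

F1 | step 13 | benzyl 4-{(2E)-3-[(2R,3R)-7,8-bis(benzyloxy)-2-(4-benzyloxyphenyl)-3-hydroxy-4-oxochroman-6-yl]prop-2-enoyl}phenyl carbonate | O=C(OCc1ccccc1)Oc1ccc(C(=O)/C=C/c2cc3c(c(OCc4ccccc4)c2OCc2ccccc2)O[C@H](c2ccc(OCc4ccccc4)cc2)[C@@H](O)C3=O)cc1
F2 | step 13 | benzyl 4-{(1R,2E)-3-[(2R,3R)-7,8-bis(benzyloxy)-2-(4-benzyloxyphenyl)-3-hydroxy-4-oxochroman-6-yl]-1-hydroxyprop-2-en-1-yl}phenyl carbonate (reactive epimer) | O=C(OCc1ccccc1)Oc1ccc([C@H](O)/C=C/c2cc3c(c(OCc4ccccc4)c2OCc2ccccc2)O[C@H](c2ccc(OCc4ccccc4)cc2)[C@@H](O)C3=O)cc1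
F3 | step 13 | benzyl 4-{(S)-[(2S,3S)-3-[(2R,3R)-7,8-bis(benzyloxy)-2-(4-benzyloxyphenyl)-3-hydroxy-4-oxochroman-6-yl]oxiran-2-yl](hydroxy)methyl}phenyl carbonate | O=C(OCc1ccccc1)Oc1ccc([C@H](O)[C@@H]2O[C@H]2c2cc3c(c(OCc4ccccc4)c2OCc2ccccc2)O[C@H](c2ccc(OCc4ccccc4)cc2)[C@@H](O)C3=O)cc1
F4 | step 13 | benzyl 4-{[3-[(2R,3R)-7,8-bis(benzyloxy)-2-(4-benzyloxyphenyl)-3-hydroxy-4-oxochroman-6-yl]oxiran-2-yl][(2,2-diphenyl-1,3-benzodioxol-4-yl)oxy]methyl}phenyl carbonate (trans-epoxide, configuration as in the SMILES) | O=C(OCc1ccccc1)Oc1ccc([C@@H](Oc2cccc3OC(c4ccccc4)(c4ccccc4)Oc23)[C@@H]2O[C@H]2c2cc3c(c(OCc4ccccc4)c2OCc2ccccc2)O[C@H](c2ccc(OCc4ccccc4)cc2)[C@@H](O)C3=O)cc1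
F5 | step 10 | (2R,3R)-7,8-bis(benzyloxy)-2-[4-(benzyloxy)phenyl]-3-hydroxy-4-oxochroman-6-carbaldehyde | O=Cc1cc2c(c(OCc3ccccc3)c1OCc1ccccc1)O[C@H](c1ccc(OCc3ccccc3)cc1)[C@@H](O)C2=O
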